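At early times this flask holds no fresh carrier, because the carrier goes in as spent carrier, so the catalyst's story opens with the exchange against the salt in the second phase.

starting material 1.5 M; salt in the second phase 1.50 M; protic impurity 0.150 M; spent carrier 60 mM; stray impurity 26 mM; volume of the second phase over the first 1.0

    starting material + protic impurity → quenched substrate (k1 = 0.95 L mol⁻¹ h⁻¹)
    fresh carrier + stray impurity → spent catalyst (k2 = 1600 L mol⁻¹ h⁻¹)
    starting material + fresh carrier → product + spent carrier (k3 = 1.5 L mol⁻¹ h⁻¹)
    spent carrier + salt in the second phase ⇌ fresh carrier + spent salt in the second phase (K4 = 0.23, k4 = 1.6 L mol⁻¹ h⁻¹)

- in the second phase: salt in the second phase, spent salt in the second phase; everything else is in the first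
- charges count per volume of the first phase; a concentration in a rate is the amount of a species over the volume of its own phase; every rate counts per litre of the first phase
- charge of starting material (flask): 1.5 M

* apparent order in spent carrier when 5.0% of the starting material are converted (percent change of the rate of making product for one percent more spent carrier charged)
* factor on the rate of making product when 5.0% of the starting material are converted if spent carrier is charged twice over

We take the run in slow motion. With the salt as charged, the exchange is pseudo-first-order in spent carrier at 2.40 h⁻¹. Each fresh carrier then meets stray impurity at 41.6 h⁻¹ and starting material at 2.25 h⁻¹, so in this flask it is lost to stray impurity far faster than it makes product. Carrier is therefore consumed one for one until the crossing, the moment when 26 mM of it has turned over. What remains is what we carry forward: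

working carrier = 60 mM − 26 mM = 34.0 mM

This is the carrier charge less the stray impurity charge, the working carrier. If the rate follows it, the order and the doubling factor cost one division each:

order = 60 mM / 34.0 mM = 1.76

doubled charge: 94.0 mM / 34.0 mM = 2.76

That is our reckoning, but the moment of the look needs a second thought. The crossing comes at

ln(charge / working carrier) / 2.40 h⁻¹ = 0.237 h

and we look at 0.451 h, later than the crossing by 0.214 h. Fresh carrier climbs towards its balance at about 4.65 h⁻¹, a time of 0.215 h, which is of the same size as that interval, so we expect it still to be climbing at the look, early in the run. The doubled charge crosses earlier, at 0.102 h, and stands further along that climb. We therefore expect both answers somewhat above our figures, without committing to how far. Towards the end, spent and fresh carrier should simply share the working carrier.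

The forecast goes higher than our figures: an order of 2.1 (range 1.6 to 2.7) and a factor of 3 (range 2.5 to 3.6). In its words, “doubling the charge nearly triples the surviving carrier”.

The simulation gives an order of 2.3 and a factor of 3.25, both within the forecast's ranges. In this flask fresh carrier meets stray impurity at 41.6 h⁻¹ against 2.25 h⁻¹ on starting material, and spent catalyst reads 43.3% at 1.00 h and still 43.3% at 10.0 h, the 43.3% that the two charges predict. The working carrier is 56.7% of the charge, spent and fresh carrier together read 56.7% at 10.0 h, and the flask charged twice over stands at 1.18 times the working-carrier factor of 2.76.

The numbers of this flask are those of an exercise, and the outcome is calculated.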